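# Synthesis proposal for CNP0330581.1: Ireland–Claisen ring contraction of a cyclobutane-fused lactone to forge C9–C10

## The problem

The target is a rearranged labdane (labdane numbering throughout) in which a trans-decalin (rings A and B) shares its C8–C9 bond with a cyclobutane (C8, C9, C14, C15), whose C9–C14 bond is in turn shared with a cyclopentanol (C9, C11, C12, C13, C14), so that C9 belongs to three rings. C8, C9 and C10 are contiguous quaternary carbons flanked by the gem-dimethyl carbon C4 and the tertiary carbinol C13; the methyl groups on C8 and C10, the C11 branch and the C6 acetate lie on the β face and the four-membered ring on the α face. Seven stereocentres must be set (C5, C6, C8, C9, C10, C13, C14): C8 dictates C9 and C14 because a four-membered ring can only be cis-fused, and C10 can control C5 (axial protonation) and C6 (hydride from the open α face). Nothing relays the C8/C9 pair to C10 unless the C9–C10 bond is itself made stereospecifically, and C13 is remote from every other centre. The α-acetoxy ketone (epimerisable C6, base-labile acetate) and the tertiary alcohol beside a strained ring (a cyclobutylcarbinyl cation would open) rule out strong acid or base late in the synthesis. The 6β oxygen is axial and syn to three methyl groups, so it cannot be delivered by an electrophile, which would enter from the α face. The feature that makes the key step possible is that C10 is allylic to the oxygen-bearing C6 through C5 while C9 is the α-carbon of a latent C11 carboxyl: the C6 allyl ester of that acid is a six-membered lactone (C11, O, C6, C7, C8, C9) whose ketene acetal can form C9–C10 by a [3,3] shift that turns the lactone into ring B.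

## Retrosynthesis

**C13–C14 and the C7 ketone (35 ⇒ 34 ⇒ 33 ⇒ 32).** The C7 ketone is taken back through alcohol 34 to silyl ether 33, and the C13–C14 bond is cut to give methyl ketone 32. This is the only ring bond that joins a carbinol carbon to a carbon that can start as an unfunctionalised CH2. Cutting C9–C11 or C12–C13 instead would demand a nucleophile at the fully substituted C9, and an aldol-type closure onto C14 would need a carbonyl that an ethylene-derived cyclobutane does not carry. Ketone 32 has one ring and two stereocentres fewer. The forward step is a Norrish–Yang cyclisation: C9 has no hydrogen, so the C14 hydrogens are the only δ-hydrogens. The methyl ketone must be the only chromophore, so C7 stays a silyl ether until the end.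

**Ring B oxygens and the side chain (32 ⇒ 31 ⇒ 30 ⇒ 28 ⇒ 27 ⇒ 26 ⇒ 24).** The 3-oxobutyl chain is cut at C11–C12 (olefination of aldehyde 28 to enone 30, then acetylation to 31 and hydrogenation to 32). The C6–O bond is traced to hydride reduction of a C6 ketone and the C7–O bond to Rubottom oxidation (26 from 24, reduced to 27). Acetoxylating a C7-ketone enolate at C6 is rejected because the oxidant would enter from the α face and give the 6α epimer; here the hydrogen, not the oxygen, is delivered from the α face. Keto ester 24 has a single carbonyl in ring B and a plain ester. The forward sequence needs enolisation of 24 toward C7 only, which the buried C5–H ensures.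

**Ring A (24 ⇒ 23 ⇒ 21).** The second C4 methyl is removed (conjugate methylation of enone 23), then the C4=C5 bond is cut (intramolecular aldol condensation of the diketone freed from ketal 21). Ring A cannot be carried through the key step (see below), so it is annulated onto the C6 ketone. Keto ketal 21 lacks ring A and the C5 stereocentre. The aldol has one productive direction, and C5 is set by axial protonation after the methyl addition.

**C6 ketone (21 ⇒ 20 ⇒ 19 ⇒ 18).** The ketone is traced through alcohol 20 to the C5=C6 alkene of ester 19, and that to acid 18. Hydroboration must place boron on C6, the alkene carbon remote from the quaternary C10.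

**C9–C10, the key disconnection (18 ⇒ 15).** Cutting C9–C10 and rejoining C11–O–C6 gives lactone 15. The ring tie forces a boat in which the carboxyl carbon C11 stacks over C5. Two consequences fix the structure of 15.

- The C10 substituent that is cis to C6 in the alkene ends trans to C11 on ring B. With a preformed 2,6,6-trimethylcyclohexenyl group that substituent would be the methyl, which would give the C10 epimer of the target. The allyl partner therefore has to be the open-chain (Z)-alkene whose chain (C1) is cis to C6 and whose methyl is trans.
- C10 can only reach the enolate face that carries C7. This requires the alkenyl group on C6 to be cis to the cyclobutane methylenes on the lactone ring, as in 15; with the alkenyl group trans to them the boat cannot be reached.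

The step removes ring B and both quaternary centres C9 and C10, leaving only C6 and C8 as controlling stereocentres. The rearrangement must outrun heterolysis of the allylic C6–O bond.

**Lactone assembly (15 ⇒ 14 ⇒ 6 + 12).** The lactone C–O bond and the C5–C6 bond are cut to aldehyde 6 and (Z)-alkenyl iodide 12 (Nozaki–Hiyama–Kishi addition, then lactonisation of hydroxy ester 14). The Z alkene would not survive a photoreaction that runs through triplet states, so the cyclobutane is made first and the alkene is attached afterwards. An ethylene photocycloaddition onto a lactone that already carries the C6 substituent would place the new ring anti to it, which is the wrong arrangement. The nearest stereocentre of 6 is quaternary and two bonds from the carbonyl, so the carbinol is set by a chiral chromium reagent. Because 6 is a single enantiomer, this reagent control fixes the syn relationship between C6 and the cyclobutane that the key step demands.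

**Building blocks (6 ⇒ 4 ⇒ 3 ⇒ 1 + 2; 12 ⇒ 7 + 8).** In 6 the ester carbon (C11) and the aldehyde carbon (C6) are rejoined as the double bond of silyl enol ether 4, which comes from cyclopentanone 3; in the forward sense ozonolysis unmasks both carbonyl groups at the right oxidation levels in one operation. Cutting the two cyclobutane bonds C8–C15 and C9–C14 of 3 leaves enone 1 and ethylene 2. A ketone is chosen as the chromophore because a chiral Lewis acid can bind it, so the absolute configuration of C8 is set in the ring-forming event; an ester or lactone offers no comparable handle. Iodide 12 comes from syn-carbocupration of propyne 8 with the Grignard reagent of chloride 7, which fixes the Z geometry.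

## Roads not taken

Alternative 1: Norrish–Yang closure of the cyclopentanol as the organising step. The cut is C13–C14; irradiation of 3-oxobutyl ketone A2 gives A1, the target with C7 as a 7β-silyl ether.

- Merits: the C–C bond is formed at an unfunctionalised cyclobutane methylene, C14 is set automatically, and no functional group is carried for the purpose.
- Weak points: it says nothing about the contiguous quaternary array C8–C9–C10 or ring B, which is the hard part. C13 is set in a biradical without a controlling element.
- Comparison: the chosen plan uses the same photoreaction as step 19 on 32, the C7 epimer of A2, so in the last steps the two are equal. The chosen plan adds a stereospecific origin for the tricyclic ketone and inherits the C13 uncertainty unchanged.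

Alternative 2: photoisomerisation of a ring-fused tropone. The cut is C9–C14; irradiation of tropone A4 as its BF3·OEt2 complex gives bicyclo[3.2.0]heptadienone A3 by disrotatory 4π closure.

- Merits: the four- and five-membered rings and quaternary C9 arise in one step from a flat precursor, and the C13 carbonyl is ready for methyl addition. This is shorter than the two separate operations (ethylene cycloaddition, Norrish–Yang) used here.
- Weak points: the closure must choose a face under the influence of C10 alone. C8 must then receive a methyl group at a fully substituted cyclobutene carbon with hydrogen delivered cis to C15. Ring B of A3 carries no oxygen, so C6 and C7 would need oxidation of unactivated C–H bonds. A4 itself needs a ring-expansion sequence.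
- Comparison: the chosen plan builds fewer rings per step, but every quaternary centre and both ring B oxygens have a defined origin.

Alternative 3: asymmetric Diels–Alder reaction of cyclobutenone A7 with silyloxydiene A6 under a chiral cationic oxazaborolidine Lewis acid, giving tricyclic cyclobutanone A5. The cuts are C7–C8 and C9–C10.

- Merits: it is convergent, ring A comes intact from a terpene building block, one catalytic step sets the absolute configuration, and the C6 oxygen and a C14 carbonyl arrive in the adduct. In these respects it is better than the chosen plan, which annulates ring A late and needs two separate reagent-controlled steps (a chiral Lewis acid in the photocycloaddition and a stoichiometric chiral chromium reagent).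
- Weak points: both reacting termini become quaternary (C8, C10) in an intermolecular step. The diene terminus C10 is fully substituted and held out of the s-cis form by the gem-dimethyl group. A5 still has hydrogen on C9, which would have to be alkylated between two quaternary carbons on the more hindered face. The C14 carbonyl must later become a C–H bearing C13.
- Comparison: the chosen plan makes C9 quaternary in the ring-forming event itself, intramolecularly, with its configuration tied to C8 by the four-membered ring.

Key step: step 7

Assumptions (remarks on the chemistry): in step 1 the (R)-configured oxazaborolidine is taken to give (1R,5R)-3, and in step 5 the (S)-ligand is taken to give the (R)-carbinol; the antipode of either is used if its sense proves opposite.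

## Route

Step 1
Reactants: 1 3-methylcyclopent-2-en-1-one; 2 ethylene
Product: 3 (1R,5R)-5-methylbicyclo[3.2.0]heptan-2-one (cis-fused)
Conditions: hν (366 nm), ethylene-saturated CH2Cl2, AlBr3 complex of (R)-3,3-bis(3,5-dimethylphenyl)-1-(2,4,6-trifluorophenyl)tetrahydro-1H,3H-pyrrolo[1,2-c][1,3,2]oxazaborole (50 mol %), −78 °C
Reagents that add atoms: none
Why: Enone–alkene [2+2] photocycloaddition under chiral Lewis acid catalysis, a known reaction type for cyclic enones: the aluminium-activated oxazaborolidine binds the carbonyl, shifts the absorption so that mainly the complex is excited at 366 nm, and screens one face of the β-carbon. The cis ring fusion is the only unstrained outcome, so the quaternary C8 and C9 are set together.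

Step 2
Reactants: 3 (1R,5R)-5-methylbicyclo[3.2.0]heptan-2-one
Product: 4 trimethyl{[(1R,5R)-5-methylbicyclo[3.2.0]hept-2-en-2-yl]oxy}silane
Conditions: LiN(iPr)2, THF, −78 °C; TMSCl; pentane, filtration, distillation
Reagents that add atoms: chlorotrimethylsilane, C[Si](C)(C)Cl
Why: Kinetic silyl enol ether formation at the C3 methylene; the other α-carbon is the tertiary ring-fusion carbon, where an enolate would place a double bond at the bridgehead of the bicyclo[3.2.0] system.

Step 3
Reactants: 4 trimethyl{[(1R,5R)-5-methylbicyclo[3.2.0]hept-2-en-2-yl]oxy}silane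
Product: 6 methyl (1R,2R)-2-methyl-2-(2-oxoethyl)cyclobutane-1-carboxylate, via aldehyde acid 5 (not isolated)
Conditions: O3, CH2Cl2–MeOH, −78 °C; Me2S, −78 → 25 °C; concentrate; then MeI, KHCO3, DMF, 25 °C
Reagents that add atoms: ozone, [O-][O+]=O; iodomethane, CI
Why: Ozonolysis of a silyl enol ether with reductive work-up turns the silyloxy carbon into a carboxylic acid (C11) and the other alkene carbon into an aldehyde (C6); O-methylation of the carboxylate with a weak base then gives the ester without epimerising the α-carbon or touching the aldehyde.

Step 4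
Reactants: 7 2-(3-chloropropyl)-2-methyl-1,3-dioxolane; 8 propyne
Product: 12 2-[(4Z)-5-iodo-4-methylpent-4-en-1-yl]-2-methyl-1,3-dioxolane, via Grignard reagent 9 (not isolated), via alkylcopper reagent 10 (not isolated), via alkenylcopper reagent 11 (not isolated)
Conditions: Mg, THF, 65 °C; CuBr·SMe2, Et2O–Me2S, −45 °C; propyne, −25 °C; I2, THF, −50 → 0 °C
Reagents that add atoms: iodine, II
Why: Alkyne carbocupration adds the alkyl group and copper syn across propyne (alkyl to the internal carbon); iodinolysis with retention places iodine cis to the chain, which is the Z geometry needed later.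

Step 5
Reactants: 6 methyl (1R,2R)-2-methyl-2-(2-oxoethyl)cyclobutane-1-carboxylate; 12 2-[(4Z)-5-iodo-4-methylpent-4-en-1-yl]-2-methyl-1,3-dioxolane
Product: 14 methyl (1R,2R)-2-[(2R,3Z)-2-hydroxy-4-methyl-7-(2-methyl-1,3-dioxolan-2-yl)hept-3-en-1-yl]-2-methylcyclobutane-1-carboxylate, via alkenylchromium reagent 13 (not isolated)
Conditions: CrCl2, NiCl2 (cat.), (S)-N-[2-(4-isopropyl-4,5-dihydro-1,3-oxazol-2-yl)-6-methylphenyl]methanesulfonamide, Et3N, THF, 25 °C
Reagents that add atoms: none
Why: Nozaki–Hiyama–Kishi addition: alkenylchromium 13 keeps the Z geometry and adds only to the aldehyde, leaving ester and ketal alone. The sulfonamide ligand on chromium sets the (R)-carbinol by reagent control, since the only nearby stereocentre of 6 is quaternary and two bonds from the carbonyl.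

Step 6
Reactants: 14 methyl (1R,2R)-2-[(2R,3Z)-2-hydroxy-4-methyl-7-(2-methyl-1,3-dioxolan-2-yl)hept-3-en-1-yl]-2-methylcyclobutane-1-carboxylate
Product: 15 (1R,4R,6R)-6-methyl-4-[(1Z)-2-methyl-5-(2-methyl-1,3-dioxolan-2-yl)pent-1-en-1-yl]-3-oxabicyclo[4.2.0]octan-2-one (alkenyl group cis to the cyclobutane methylenes)
Conditions: DBU (cat.), PhMe, 60 °C; chromatography on SiO2
Reagents that add atoms: none
Why: Base-catalysed transesterification closes the cis-fused δ-lactone without acid, which would ionise the allylic alcohol and open the ketal; the carbinol configuration is retained because the C6–O bond is not broken.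

Step 7
Reactants: 15 (1R,4R,6R)-6-methyl-4-[(1Z)-2-methyl-5-(2-methyl-1,3-dioxolan-2-yl)pent-1-en-1-yl]-3-oxabicyclo[4.2.0]octan-2-one
Product: 18 (1S,2S,6R)-2,6-dimethyl-2-[3-(2-methyl-1,3-dioxolan-2-yl)propyl]bicyclo[4.2.0]oct-3-ene-1-carboxylic acid, via silyl ketene acetal 16 (not isolated), via silyl ester 17 (not isolated)
Conditions: LiN(iPr)2, TBSCl, THF–DMPU, −78 °C; PhMe, 110 °C; aq. K2CO3–MeOH, then NaH2PO4 (pH 5)
Reagents that add atoms: none
Why: Deprotonation at C9 and O-silylation give ketene acetal 16; on heating C9 bonds to C10 as the O–C6 bond breaks in a suprafacial [3,3] shift, and the resulting silyl ester 17 is hydrolysed to 18. The closest known reaction type is the Ireland–Claisen ring contraction of six-membered lactone silyl ketene acetals bearing an alkenyl group on the carbinol carbon, which runs through a boat because the ring tie excludes the chair. Ring B closes as a six-membered ring holding both carbons of the reacting alkene (6-endo with respect to C5=C10) inside a bicyclo[2.2.2]octane-like array. C9 is set by C8: the cyclobutane keeps C15 in the enolate plane, so C10 can only arrive on the face carrying C7, which leaves C11 cis to the C8 methyl. C10 is set by C6: the new bond forms on the alkene face from which oxygen departs, and in the boat the chain that was cis to C6 ends trans to C11 while the methyl ends cis to it, as the target requires. The step needs rearrangement to outrun heterolysis of the allylic C6–O bond. A hydrogen on C5 (nothing beneath the silyloxy group), a non-polar solvent and the syn arrangement of 15 serve this end. The step creates the vicinal quaternary carbons C9 and C10 in one event.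

Step 8
Reactants: 18 (1S,2S,6R)-2,6-dimethyl-2-[3-(2-methyl-1,3-dioxolan-2-yl)propyl]bicyclo[4.2.0]oct-3-ene-1-carboxylic acid
Product: 19 methyl ester of 18
Conditions: MeI, K2CO3, DMF, 25 °C
Reagents that add atoms: iodomethane, CI
Why: O-alkylation of the carboxylate is insensitive to the hindrance around C9 and leaves the ketal and alkene alone.

Step 9
Reactants: 19 methyl ester of 18
Product: 20 6-hydroxy ester (hydroxyl on C6 of the saturated ring B; C6 epimers, both used)
Conditions: 9-BBN, THF, 65 °C; NaOH, H2O2, 0 °C
Reagents that add atoms: hydrogen peroxide, OO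
Why: Hydroboration–oxidation; the bulky borane places boron on C6, the alkene carbon away from the quaternary C10, and the C6 configuration is erased in the next step.

Step 10
Reactants: 20 6-hydroxy ester
Product: 21 6-keto ester with the ketal-protected 4-oxopentyl chain on C10
Conditions: Dess–Martin periodinane, NaHCO3, CH2Cl2, 25 °C
Reagents that add atoms: none
Why: Standard oxidation of a secondary alcohol under buffered conditions that keep the ketal.

Step 11
Reactants: 21 6-keto ester with the ketal-protected 4-oxopentyl chain on C10
Product: 23 tricyclic enone (ring A closed, C4=C5 conjugated with the C6 ketone, one methyl on C4), via diketone 22 (not isolated)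
Conditions: 1 M HCl, THF, 25 °C; then NaOMe, MeOH, 50 °C
Reagents that add atoms: none
Why: Ketal hydrolysis followed by intramolecular aldol condensation of a 1,7-diketone to a 2-alkylidene cyclohexanone. Only attack of the C5 enolate on the C4 carbonyl can dehydrate to a conjugated enone; the competing aldol (C3 onto C6) would need a bridgehead alkene and is expected to revert.

Step 12
Reactants: 23 tricyclic enone
Product: 24 4,4-dimethyl 6-keto ester with trans ring fusion (5α-H)
Conditions: Me2CuLi, BF3·OEt2, Et2O, −78 → −30 °C; AcOH–THF quench at −78 °C
Reagents that add atoms: lithium dimethylcuprate, [Li+].C[Cu-]C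
Why: Cuprate conjugate addition to an s-cis β,β-disubstituted enone (as with pulegone-type enones) completes the gem-dimethyl carbon C4, which is not stereogenic. C5 is set by kinetic axial protonation of the enolate on the α face, the β face being screened by the C10 methyl and the 4β methyl; the trans fusion is also the more stable one.

Step 13
Reactants: 24 4,4-dimethyl 6-keto ester
Product: 26 7α-triethylsilyloxy 6-keto ester, via triethylsilyl enol ether 25 (not isolated)
Conditions: LiN(iPr)2, THF, −78 °C; TESCl; then mCPBA, NaHCO3, hexane–CH2Cl2, −15 °C
Reagents that add atoms: chlorotriethylsilane, CC[Si](Cl)(CC)CC; 3-chloroperbenzoic acid, OOC(=O)c1cccc(Cl)c1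
Why: Kinetic enolisation occurs at C7 because the C5 hydrogen lies between two quaternary carbons. Rubottom oxidation (epoxidation from the α face, then 1,4-silyl shift) gives the α-silyloxy ketone; the C7 configuration is immaterial because C7 ends as a ketone.

Step 14
Reactants: 26 7α-triethylsilyloxy 6-keto ester
Product: 27 6β,11-diol 7α-triethylsilyl ether
Conditions: LiAlH4, THF, 0 → 65 °C
Reagents that add atoms: none
Why: Hydride reaches C6 from the α face because the β (axial) approach is closed by three syn-axial methyl groups (on C4, C8 and C10), giving the 6β alcohol. The ester is reduced to the neopentyl alcohol in the same operation.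

Step 15
Reactants: 27 6β,11-diol 7α-triethylsilyl ether
Product: 28 11-aldehyde with free 6β-hydroxyl
Conditions: TEMPO (cat.), PhI(OAc)2, CH2Cl2, 25 °C
Reagents that add atoms: none
Why: Oxoammonium oxidation takes the primary alcohol and leaves the axial, heavily screened secondary 6β-hydroxyl. A lactol between C11 and the C6 oxygen would force ring B into a boat, so over-oxidation to a lactone is not expected.

Step 16
Reactants: 28 11-aldehyde; 29 dimethyl (2-oxopropyl)phosphonate
Product: 30 (E)-enone (C11=C12–C13(=O)CH3 on C9) with free 6β-hydroxyl
Conditions: LiCl, iPr2NEt, MeCN, 25–40 °C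
Reagents that add atoms: none
Why: Horner–Wadsworth–Emmons olefination under mild amine/lithium salt conditions; the aldehyde has no α-hydrogen, so the base can do no harm.

Step 17
Reactants: 30 (E)-enone with free 6β-hydroxyl
Product: 31 6β-acetate of 30
Conditions: Ac2O, DMAP, Et3N, PhMe, 80 °C
Reagents that add atoms: acetic anhydride, CC(=O)OC(C)=O
Why: Nucleophile-catalysed acylation under forcing conditions for a hindered axial alcohol; the trans-diaxial silyl ether on C7 cannot migrate.

Step 18
Reactants: 31 6β-acetate of 30
Product: 32 3-oxobutyl ketone (6β-OAc, 7α-OTES)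
Conditions: H2 (1 atm), Pd/C, EtOAc, 25 °C
Reagents that add atoms: none
Why: Hydrogenation of the only alkene, a disubstituted enone double bond; acetate and silyl ether are inert.

Step 19
Reactants: 32 3-oxobutyl ketone
Product: 33 7α-triethylsilyl ether of the 7-alcohol corresponding to the target (cyclopentanol closed)
Conditions: hν (300 nm, Pyrex), degassed t-BuOH–PhH, 25 °C
Reagents that add atoms: none
Why: Norrish–Yang cyclisation: the excited methyl ketone has no γ-hydrogen (C9 is quaternary), so it abstracts a δ-hydrogen from C14, and the 1,5-biradical closes C13–C14 to the five-membered ring. C14 must be cis-fused. At C13 the hydroxyl is expected on the convex face beside the remaining C14 hydrogen, but this is the least controlled centre of the route.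

Step 20
Reactants: 33 7α-triethylsilyl ether
Product: 34 7α-alcohol (6β-acetoxy-7α,13-diol)
Conditions: HF·pyridine, pyridine–THF, 0 → 25 °C
Reagents that add atoms: none
Why: Buffered fluoride desilylation spares the acetate and the tertiary alcohol; the acetate cannot migrate to the trans-diaxial C7 oxygen.

Step 21
Reactants: 34 7α-alcohol
Product: 35 CNP0330581.1
Conditions: Dess–Martin periodinane, NaHCO3, CH2Cl2, 0 °C
Reagents that add atoms: none
Why: Neutral oxidation of the secondary alcohol to the C7 ketone leaves the tertiary alcohol untouched and does not epimerise the adjacent acetoxy-bearing C6.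

## Compound list

1 | 3-methylcyclopent-2-en-1-one | CC1=CC(=O)CC1 | starting material
2 | ethylene | C=C | starting material
3 | (1R,5R)-5-methylbicyclo[3.2.0]heptan-2-one (cis-fused) | O=C1[C@@H]2CC[C@]2(C)CC1 | intermediate
4 | trimethyl{[(1R,5R)-5-methylbicyclo[3.2.0]hept-2-en-2-yl]oxy}silane | C[Si](C)(C)OC1=CC[C@@]2(C)CC[C@@H]12 | intermediate
5 | (1R,2R)-2-methyl-2-(2-oxoethyl)cyclobutane-1-carboxylic acid (not isolated) | OC(=O)[C@@H]1CC[C@]1(C)CC=O | intermediate
6 | methyl (1R,2R)-2-methyl-2-(2-oxoethyl)cyclobutane-1-carboxylate | COC(=O)[C@@H]1CC[C@]1(C)CC=O | intermediate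
7 | 2-(3-chloropropyl)-2-methyl-1,3-dioxolane | ClCCCC1(C)OCCO1 | starting material
8 | propyne | CC#C | starting material
9 | [3-(2-methyl-1,3-dioxolan-2-yl)propyl]magnesium chloride (not isolated) | Cl[Mg]CCCC1(C)OCCO1 | intermediate
10 | [3-(2-methyl-1,3-dioxolan-2-yl)propyl]copper, magnesium halide complex (not isolated) | [Cu]CCCC1(C)OCCO1 | intermediate
11 | (Z)-[2-methyl-5-(2-methyl-1,3-dioxolan-2-yl)pent-1-en-1-yl]copper (not isolated) | [Cu]/C=C(/C)CCCC1(C)OCCO1 | intermediate
12 | 2-[(4Z)-5-iodo-4-methylpent-4-en-1-yl]-2-methyl-1,3-dioxolane | I/C=C(/C)CCCC1(C)OCCO1 | intermediate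
13 | (Z)-[2-methyl-5-(2-methyl-1,3-dioxolan-2-yl)pent-1-en-1-yl]chromium dichloride (trivalent chromium; not isolated) | Cl[Cr](Cl)/C=C(/C)CCCC1(C)OCCO1 | intermediate
14 | methyl (1R,2R)-2-[(2R,3Z)-2-hydroxy-4-methyl-7-(2-methyl-1,3-dioxolan-2-yl)hept-3-en-1-yl]-2-methylcyclobutane-1-carboxylate | COC(=O)[C@@H]1CC[C@]1(C)C[C@@H](O)/C=C(/C)CCCC1(C)OCCO1 | intermediate
15 | (1R,4R,6R)-6-methyl-4-[(1Z)-2-methyl-5-(2-methyl-1,3-dioxolan-2-yl)pent-1-en-1-yl]-3-oxabicyclo[4.2.0]octan-2-one (syn-lactone) | O=C1O[C@@H](/C=C(/C)CCCC3(C)OCCO3)C[C@@]2(C)CC[C@@H]12 | intermediate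
16 | tert-butyldimethylsilyl ketene acetal of 15 (C9=C11, exocyclic to the cyclobutane; not isolated) | CC(C)(C)[Si](C)(C)OC1=C2CC[C@]2(C)C[C@H](/C=C(/C)CCCC3(C)OCCO3)O1 | intermediate
17 | tert-butyldimethylsilyl ester of 18 (not isolated) | CC(C)(C)[Si](C)(C)OC(=O)[C@@]12CC[C@]1(C)CC=C[C@]2(C)CCCC1(C)OCCO1 | intermediate
18 | (1S,2S,6R)-2,6-dimethyl-2-[3-(2-methyl-1,3-dioxolan-2-yl)propyl]bicyclo[4.2.0]oct-3-ene-1-carboxylic acid (ring B with C5=C6; C8-Me, C10-Me and CO2H on one face, cyclobutane on the other) | OC(=O)[C@@]12CC[C@]1(C)CC=C[C@]2(C)CCCC1(C)OCCO1 | intermediate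
19 | methyl ester of 18 | COC(=O)[C@@]12CC[C@]1(C)CC=C[C@]2(C)CCCC1(C)OCCO1 | intermediate
20 | 6-hydroxy derivative of 19 with saturated ring B (C6 epimers) | COC(=O)[C@@]12CC[C@]1(C)CC(O)C[C@]2(C)CCCC1(C)OCCO1 | intermediate
21 | 6-keto ester with ketal-protected 4-oxopentyl chain on C10 | COC(=O)[C@@]12CC[C@]1(C)CC(=O)C[C@]2(C)CCCC1(C)OCCO1 | intermediate
22 | 6-keto ester with free 4-oxopentyl chain (diketone; not isolated) | COC(=O)[C@@]12CC[C@]1(C)CC(=O)C[C@]2(C)CCCC(C)=O | intermediate
23 | tricyclic enone: ring A closed, C4=C5 conjugated with C6=O, one methyl on C4; 8β-Me, 10β-Me, 9β-CO2Me, cyclobutane α | COC(=O)[C@@]12CC[C@]1(C)CC(=O)C1=C(C)CCC[C@@]12C | intermediate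
24 | 4,4-dimethyl 6-keto ester, trans-fused (5α-H) | COC(=O)[C@@]12CC[C@]1(C)CC(=O)[C@H]1C(C)(C)CCC[C@@]12C | intermediate
25 | triethylsilyl enol ether of 24 (C6=C7; not isolated) | CC[Si](CC)(CC)OC1=C[C@@]2(C)CC[C@@]2(C(=O)OC)[C@@]2(C)CCCC(C)(C)[C@H]12 | intermediate
26 | 7α-triethylsilyloxy 6-keto ester | O=C1[C@@H](O[Si](CC)(CC)CC)[C@@]2(C)CC[C@@]2(C(=O)OC)[C@@]2(C)CCCC(C)(C)[C@H]12 | intermediate
27 | 6β,11-diol 7α-triethylsilyl ether | O[C@@H]1[C@@H](O[Si](CC)(CC)CC)[C@@]2(C)CC[C@@]2(CO)[C@@]2(C)CCCC(C)(C)[C@H]12 | intermediate
28 | 11-aldehyde, 6β-hydroxy, 7α-triethylsilyloxy | O[C@@H]1[C@@H](O[Si](CC)(CC)CC)[C@@]2(C)CC[C@@]2(C=O)[C@@]2(C)CCCC(C)(C)[C@H]12 | intermediate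
29 | dimethyl (2-oxopropyl)phosphonate | COP(=O)(CC(C)=O)OC | starting material
30 | (E)-3-oxobut-1-enyl side chain on C9, 6β-hydroxy, 7α-triethylsilyloxy | O[C@@H]1[C@@H](O[Si](CC)(CC)CC)[C@@]2(C)CC[C@@]2(/C=C/C(C)=O)[C@@]2(C)CCCC(C)(C)[C@H]12 | intermediate
31 | 6β-acetate of 30 | CC(=O)O[C@@H]1[C@@H](O[Si](CC)(CC)CC)[C@@]2(C)CC[C@@]2(/C=C/C(C)=O)[C@@]2(C)CCCC(C)(C)[C@H]12 | intermediate
32 | 3-oxobutyl ketone, 6β-acetoxy, 7α-triethylsilyloxy | CC(=O)O[C@@H]1[C@@H](O[Si](CC)(CC)CC)[C@@]2(C)CC[C@@]2(CCC(C)=O)[C@@]2(C)CCCC(C)(C)[C@H]12 | intermediate
33 | tetracyclic cyclopentanol, 6β-acetoxy, 7α-triethylsilyloxy | CC(=O)O[C@@H]1[C@@H](O[Si](CC)(CC)CC)[C@@]2(C)C[C@H]3[C@@]2(CC[C@]3(C)O)[C@@]2(C)CCCC(C)(C)[C@H]12 | intermediate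
34 | tetracyclic 6β-acetoxy-7α,13-diol | CC(=O)O[C@@H]1[C@@H](O)[C@@]2(C)C[C@H]3[C@@]2(CC[C@]3(C)O)[C@@]2(C)CCCC(C)(C)[C@H]12 | intermediate
35 | CNP0330581.1 | CC(=O)O[C@@H]1C(=O)[C@@]2(C)C[C@H]3[C@@]2(CC[C@]3(C)O)[C@@]2(C)CCCC(C)(C)[C@H]12 | target

## Step count and least certain steps

Total step count: 21. Longest linear sequence: 20 (steps 1–3 and 5–21; step 4 is the side branch).

Acid 18 is the point for upgrading the optical purity by crystallisation.

**Step 7 (key step).** The likely failure is heterolysis of the allylic C6–O bond of the ketene acetal (the cation is tertiary at C10) with elimination or recombination before the crowded boat is reached. C-silylation of the hindered enolate is a second possibility. The fallback sets out from 14 and returns at 19. The carbinol is converted with diethyl chlorophosphate and pyridine into allylic phosphate F1. The potassium ester enolate (KN(SiMe3)2, THF, −78 °C) then closes ring B by intramolecular SN2′ alkylation at C10, forming the same C9–C10 bond without heating and giving ester 19 directly. The enolate face is still fixed by the C7 tether. The configuration at C10 then depends on the syn course of the displacement, which is not enforced as it is in the Claisen boat.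

**Step 1.** Enantioselection may be insufficient: the five-membered enone and the small, undiscriminating ethylene give the catalyst little to work with, and photoreaction of uncomplexed enone erodes the selectivity. The fallback sets out from 1 and 2 and returns at 15. Direct irradiation without the Lewis acid (Pyrex, CH2Cl2, −70 °C) gives 3 as the racemate, and steps 2 and 3 then give racemic 6. Step 5 sets the (R)-carbinol on both enantiomers, so 14 forms together with its cyclobutane diastereomer, hydroxy ester F2. Lactonisation as in step 6 gives 15 and anti-lactone F3, which differ in the relative configuration of C6 and C8 and are separated by chromatography. Absolute configuration then rests on the chromium reagent alone, at the cost of half of the material. The same separation removes whatever F3 arises from the minor enantiomer when step 1 is only partly selective.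

**Step 19.** Hydrogen abstraction from other sites (C7–H beside the silyl ether) or α-cleavage may compete, and the biradical may close with the wrong facial sense at C13. The fallback for the second case sets out from 32 and returns at 33. If irradiation delivers mainly the C13 epimer F4, dehydration with Burgess reagent gives the C12–C13 alkene F5. Mukaiyama hydration (Co(acac)2, PhSiH3, O2, iPrOH) then places the hydroxyl on the convex face of the bicyclo[3.2.0] unit by oxygen capture of the tertiary radical, giving 33. C13 is thus set by reagent approach instead of biradical geometry.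

**Step 12.** Steric screening of C4 may divert the cuprate to 1,2-addition or simple enolisation. The fallback sets out from 23 and returns at 24. Luche reduction (NaBH4, CeCl3) gives allylic alcohol F6. Hydroxyl-directed Simmons–Smith cyclopropanation (Et2Zn, CH2I2) gives cyclopropyl carbinol F7, and Dess–Martin oxidation gives cyclopropyl ketone F8. Brief Li/NH3 reduction at −78 °C cleaves the external cyclopropane bond, turning its CH2 into the second C4 methyl, and the enolate is protonated at C5 as in step 12.

**Step 17.** Acylation of the triply screened axial hydroxyl may stall, or the silyl ether may be lost under forcing conditions. The fallback sets out from 26 and returns at 31. After LiAlH4 reduction the aluminium alkoxides are acetylated in the same flask (Ac2O, DMAP, pyridine) to diacetate F9. The primary acetate alone is removed (K2CO3, MeOH, 0 °C) to give alcohol F10. Dess–Martin oxidation gives aldehyde F11, and olefination with 29 (LiCl, iPr2NEt) gives 31.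

## Further compounds

F1 | step 7 | methyl (1R,2R)-2-[(2R,3Z)-2-(diethoxyphosphoryloxy)-4-methyl-7-(2-methyl-1,3-dioxolan-2-yl)hept-3-en-1-yl]-2-methylcyclobutane-1-carboxylate | COC(=O)[C@@H]1CC[C@]1(C)C[C@@H](OP(=O)(OCC)OCC)/C=C(/C)CCCC1(C)OCCO1
F2 | step 1 | methyl (1S,2S)-2-[(2R,3Z)-2-hydroxy-4-methyl-7-(2-methyl-1,3-dioxolan-2-yl)hept-3-en-1-yl]-2-methylcyclobutane-1-carboxylate | COC(=O)[C@H]1CC[C@@]1(C)C[C@@H](O)/C=C(/C)CCCC1(C)OCCO1
F3 | step 1 | (1S,4R,6S)-6-methyl-4-[(1Z)-2-methyl-5-(2-methyl-1,3-dioxolan-2-yl)pent-1-en-1-yl]-3-oxabicyclo[4.2.0]octan-2-one (anti-lactone) | O=C1O[C@@H](/C=C(/C)CCCC3(C)OCCO3)C[C@]2(C)CC[C@H]12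
F4 | step 19 | C13 epimer of 33 | CC(=O)O[C@@H]1[C@@H](O[Si](CC)(CC)CC)[C@@]2(C)C[C@H]3[C@@]2(CC[C@@]3(C)O)[C@@]2(C)CCCC(C)(C)[C@H]12
F5 | step 19 | C12–C13 alkene from dehydration of F4 | CC(=O)O[C@@H]1[C@@H](O[Si](CC)(CC)CC)[C@@]2(C)C[C@H]3[C@@]2(CC=C3C)[C@@]2(C)CCCC(C)(C)[C@H]12
F6 | step 12 | allylic alcohol from 23 (C6 carbinol, configuration immaterial) | COC(=O)[C@@]12CC[C@]1(C)CC(O)C1=C(C)CCC[C@@]12C
F7 | step 12 | C4–C5 cyclopropane of F6 (cyclopropane syn to the hydroxyl) | COC(=O)[C@@]12CC[C@]1(C)CC(O)C13CC3(C)CCC[C@@]12C
F8 | step 12 | cyclopropyl ketone from F7 | COC(=O)[C@@]12CC[C@]1(C)CC(=O)C13CC3(C)CCC[C@@]12C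
F9 | step 17 | 6β,11-diacetate 7α-triethylsilyl ether | CC(=O)O[C@@H]1[C@@H](O[Si](CC)(CC)CC)[C@@]2(C)CC[C@@]2(COC(C)=O)[C@@]2(C)CCCC(C)(C)[C@H]12
F10 | step 17 | 6β-acetoxy 11-alcohol 7α-triethylsilyl ether | CC(=O)O[C@@H]1[C@@H](O[Si](CC)(CC)CC)[C@@]2(C)CC[C@@]2(CO)[C@@]2(C)CCCC(C)(C)[C@H]12
F11 | step 17 | 6β-acetoxy 11-aldehyde 7α-triethylsilyl ether | CC(=O)O[C@@H]1[C@@H](O[Si](CC)(CC)CC)[C@@]2(C)CC[C@@]2(C=O)[C@@]2(C)CCCC(C)(C)[C@H]12
A1 | alternative 1 | 7β-triethylsilyloxy analogue of the target (photoproduct) | CC(=O)O[C@@H]1[C@H](O[Si](CC)(CC)CC)[C@@]2(C)C[C@H]3[C@@]2(CC[C@]3(C)O)[C@@]2(C)CCCC(C)(C)[C@H]12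
A2 | alternative 1 | 3-oxobutyl ketone, 6β-acetoxy, 7β-triethylsilyloxy | CC(=O)O[C@@H]1[C@H](O[Si](CC)(CC)CC)[C@@]2(C)CC[C@@]2(CCC(C)=O)[C@@]2(C)CCCC(C)(C)[C@H]12
A3 | alternative 2 | bicyclo[3.2.0]hepta-3,6-dien-2-one fused to the decalin | O=C1C=C[C@@]23[C@@H]1C=C2CC[C@H]1C(C)(C)CCC[C@@]13C
A4 | alternative 2 | decalin-fused tropone | O=C1C=CC2=C(CC[C@H]3C(C)(C)CCC[C@]23C)C=C1
A5 | alternative 3 | tricyclic cyclobutanone with C5–C6 silyl enol ether | C[C@]12CC(=O)[C@H]1[C@@]1(C)CCCC(C)(C)C1=C(O[Si](C)(C)C(C)(C)C)C2
A6 | alternative 3 | tert-butyldimethyl{[1-(2,6,6-trimethylcyclohex-1-en-1-yl)ethenyl]oxy}silane | C=C(O[Si](C)(C)C(C)(C)C)C1=C(C)CCCC1(C)C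
A7 | alternative 3 | 3-methylcyclobut-2-en-1-one | CC1=CC(=O)C1
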